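**Retrosynthetic overview**

- Feature: the oxirane ring O–C8–C9 is the only ring to be built. Its fully substituted carbon C8 carries, besides the ring atoms, only the benzene ring and the acyloxymethyl carbon C10, so the ring CH2 (C9) is one methylene added to a ketone C8=O.
- Key disconnection: C8–C9 and C9–O, back to an aryl acyloxymethyl ketone and dimethylsulfoxonium methylide under chiral LaLi3(binaphthoxide)3 catalysis (enantioselective Corey–Chaykovsky epoxidation), which sets C8.
- Masking: the aldehyde is carried as a vinyl group (ozonolysis last) and the aryl ester as a triisopropylsilyl ether (exchanged after the epoxidation), because the ylide would attack an aldehyde or an aryl ester.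
- The ketone comes from 1-(4-bromo-2-hydroxyphenyl)ethanone by O-silylation, α-bromination, carboxylate displacement and Stille vinylation; the benzene ring is bought.

Key step: step 6

Assumption: the (S)-binaphthoxide catalyst is taken to turn aryl methyl ketones into (S)-2-aryl-2-methyloxiranes. With the acyloxymethyl arm in the place of methyl, the (R)-binaphthoxide catalyst should then give the (R)-epoxide. If a calibration run shows the opposite sense, the ligand antipode is exchanged and nothing else changes.

**Step 1**
Reactants: 1 1-(4-bromo-2-hydroxyphenyl)ethan-1-one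
Product: 2 1-[4-bromo-2-(triisopropylsilyloxy)phenyl]ethan-1-one
Conditions: TIPSCl, imidazole, DMF, rt to 40 °C
Reagents that add atoms: chlorotri(propan-2-yl)silane, CC(C)[Si](Cl)(C(C)C)C(C)C
Why: Imidazole-promoted O-silylation of the phenol, with the bulky triisopropylsilyl group chosen because it should survive the basic ylide step and still leave with fluoride.

**Step 2**
Reactants: 2 1-[4-bromo-2-(triisopropylsilyloxy)phenyl]ethan-1-one
Product: 4 2-bromo-1-[4-bromo-2-(triisopropylsilyloxy)phenyl]ethan-1-one, via trimethylsilyl enol ether 3 (not isolated)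
Conditions: TMSOTf, Et3N, CH2Cl2, 0 °C; then NBS, 0 °C
Reagents that add atoms: N-bromosuccinimide, O=C1CCC(=O)N1Br
Why: Soft enolisation of the methyl ketone to its silyl enol ether followed by electrophilic bromination should give clean α-monobromination without acid, so the aryl silyl ether and the ring stay untouched.

**Step 3**
Reactants: 4 2-bromo-1-[4-bromo-2-(triisopropylsilyloxy)phenyl]ethan-1-one; 5 3-methylbutanoic acid
Product: 6 2-[4-bromo-2-(triisopropylsilyloxy)phenyl]-2-oxoethyl 3-methylbutanoate
Conditions: i-Pr2NEt, MeCN, rt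
Reagents that add atoms: 3-methylbutanoic acid (5), CC(C)CC(=O)O
Why: SN2 displacement of the activated α-bromo ketone by the ammonium carboxylate (phenacyl ester formation) is fast at room temperature, and the carbonate-free, fluoride-free medium should leave the aryl silyl ether in place.

**Step 4**
Reactants: 6 2-[4-bromo-2-(triisopropylsilyloxy)phenyl]-2-oxoethyl 3-methylbutanoate; 7 tributyl(vinyl)stannane
Product: 8 2-[4-ethenyl-2-(triisopropylsilyloxy)phenyl]-2-oxoethyl 3-methylbutanoate
Conditions: Pd(PPh3)4 (cat.), BHT (trace), toluene, 100 °C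
Reagents that add atoms: tributyl(vinyl)stannane (7), C=C[Sn](CCCC)(CCCC)CCCC
Why: Stille coupling, in which zerovalent palladium inserts easily into the aryl bromide para to the ketone and the neutral conditions spare the α-acyloxy ketone and the silyl ether.

**Step 5**
Reactants: 9 trimethylsulfoxonium iodide
Product: 10 dimethylsulfoxonium methylide (titrated THF solution, kept under argon)
Conditions: NaH, THF, reflux; filtered from solids
Reagents that add atoms: none
Why: Deprotonation of the sulfoxonium salt by NaH is the standard preparation of the Corey–Chaykovsky reagent, and filtration removes excess hydride that would otherwise enolise the ketone in the next step.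

**Step 6**
Reactants: 8 2-[4-ethenyl-2-(triisopropylsilyloxy)phenyl]-2-oxoethyl 3-methylbutanoate; 10 dimethylsulfoxonium methylide
Product: 12 [(2R)-2-[4-ethenyl-2-(triisopropylsilyloxy)phenyl]oxiran-2-yl]methyl 3-methylbutanoate, via sulfoxonium betaine 11 (not isolated)
Conditions: LaLi3[(R)-binaphthoxide]3 (5 mol%), tris(2,4,6-trimethoxyphenyl)phosphine oxide (5 mol%), 5 Å MS, THF, rt
Reagents that add atoms: dimethylsulfoxonium methylide (10), C[S+](C)(=O)[CH2-]
Why: Proposed new method: the closest known reaction is the LaLi3(binaphthoxide)3/phosphine oxide-catalysed Corey–Chaykovsky epoxidation of aryl methyl ketones, not yet shown on an α-acyloxy ketone; here trivalent lanthanum should bind the ketone oxygen of 8 while a lithium binaphthoxide site holds ylide 10, so that the ylide carbon C9 adds to C8 and gives betaine 11. The C8 alkoxide of 11 then expels dimethyl sulfoxide from C9 in a 3-exo-tet closure that forms C9–O and the oxirane, the only ring made in the route, without touching the configuration at C8. The new stereocenter C8 is set in the addition step by the chiral binaphthoxide pocket, which should tell the flat aryl group from the CH2 arm as it does aryl from methyl and so send the ylide to the Re face of the ketone, giving the (R)-epoxide. The step needs this enantioface selection and also chemoselectivity for the ketone over the alkyl ester, the styrene and the α-CH2 protons: the ketone is the most electrophilic carbonyl, the stabilised ylide should not add to the weakly activated styrene, the phenol is masked as a base-stable silyl ether, and no aldehyde or aryl ester is present. A 1,2-acyl shift in 11 would be reversible and would leave C8 unchanged, and only the tertiary alkoxide is placed for three-membered ring closure.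

**Step 7**
Reactants: 12 [(2R)-2-[4-ethenyl-2-(triisopropylsilyloxy)phenyl]oxiran-2-yl]methyl 3-methylbutanoate; 13 3-methylbutanoic anhydride
Product: 15 [(2R)-2-[4-ethenyl-2-(3-methylbutanoyloxy)phenyl]oxiran-2-yl]methyl 3-methylbutanoate, via caesium phenoxide 14 (not isolated)
Conditions: CsF, excess 13, DMF, 0 °C to rt
Reagents that add atoms: 3-methylbutanoic anhydride (13), CC(C)CC(=O)OC(=O)CC(C)C
Why: Fluoride-induced cleavage of the aryl silyl ether releases phenoxide 14 in the presence of excess anhydride, so O-acylation should outpace any attack of the phenoxide on the neighbouring oxirane, while the alkyl ester, the oxirane and C8 are not affected by CsF at this temperature.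

**Step 8**
Reactants: 15 [(2R)-2-[4-ethenyl-2-(3-methylbutanoyloxy)phenyl]oxiran-2-yl]methyl 3-methylbutanoate
Product: 17 [(2R)-2-[4-formyl-2-(3-methylbutanoyloxy)phenyl]oxiran-2-yl]methyl 3-methylbutanoate (CNP0274578.1), via ozonide 16 (not isolated)
Conditions: O3, CH2Cl2, −78 °C; then PPh3, −78 °C to rt
Reagents that add atoms: ozone, [O-][O+]=O
Why: Ozonolysis of the terminal styrene double bond through ozonide 16 and reduction with PPh3 should give the aryl aldehyde, since the oxirane, both esters and the acceptor-substituted ring do not react with ozone at −78 °C and C8 is not involved.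

**Compound list**

1 | 1-(4-bromo-2-hydroxyphenyl)ethan-1-one | CC(=O)c1ccc(Br)cc1O | starting material
2 | 1-[4-bromo-2-(triisopropylsilyloxy)phenyl]ethan-1-one | CC(=O)c1ccc(Br)cc1O[Si](C(C)C)(C(C)C)C(C)C | intermediate
3 | {1-[4-bromo-2-(triisopropylsilyloxy)phenyl]ethenyl}oxy(trimethyl)silane | C=C(O[Si](C)(C)C)c1ccc(Br)cc1O[Si](C(C)C)(C(C)C)C(C)C | intermediate
4 | 2-bromo-1-[4-bromo-2-(triisopropylsilyloxy)phenyl]ethan-1-one | BrCC(=O)c1ccc(Br)cc1O[Si](C(C)C)(C(C)C)C(C)C | intermediate
5 | 3-methylbutanoic acid | CC(C)CC(=O)O | starting material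
6 | 2-[4-bromo-2-(triisopropylsilyloxy)phenyl]-2-oxoethyl 3-methylbutanoate | CC(C)CC(=O)OCC(=O)c1ccc(Br)cc1O[Si](C(C)C)(C(C)C)C(C)C | intermediate
7 | tributyl(vinyl)stannane | C=C[Sn](CCCC)(CCCC)CCCC | starting material
8 | 2-[4-ethenyl-2-(triisopropylsilyloxy)phenyl]-2-oxoethyl 3-methylbutanoate | C=Cc1ccc(C(=O)COC(=O)CC(C)C)c(O[Si](C(C)C)(C(C)C)C(C)C)c1 | intermediate
9 | trimethylsulfoxonium iodide | C[S+](C)(C)=O.[I-] | starting material
10 | dimethylsulfoxonium methylide | C[S+](C)(=O)[CH2-] | intermediate
11 | (2S)-1-(dimethylsulfoxonio)-2-[4-ethenyl-2-(triisopropylsilyloxy)phenyl]-3-(3-methylbutanoyloxy)propan-2-olate (betaine, metal-bound in the flask) | CC(C)CC(=O)OC[C@@]([O-])(c1ccc(C=C)cc1O[Si](C(C)C)(C(C)C)C(C)C)C[S+](C)(C)=O | intermediate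
12 | [(2R)-2-[4-ethenyl-2-(triisopropylsilyloxy)phenyl]oxiran-2-yl]methyl 3-methylbutanoate | CC(C)CC(=O)OC[C@@]1(c2ccc(C=C)cc2O[Si](C(C)C)(C(C)C)C(C)C)CO1 | intermediate
13 | 3-methylbutanoic anhydride | CC(C)CC(=O)OC(=O)CC(C)C | starting material
14 | caesium 5-ethenyl-2-[(2R)-2-[(3-methylbutanoyloxy)methyl]oxiran-2-yl]phenolate | CC(C)CC(=O)OC[C@@]1(c2ccc(C=C)cc2[O-])CO1.[Cs+] | intermediate
15 | [(2R)-2-[4-ethenyl-2-(3-methylbutanoyloxy)phenyl]oxiran-2-yl]methyl 3-methylbutanoate | CC(C)CC(=O)OC[C@@]1(c2ccc(C=C)cc2OC(=O)CC(C)C)CO1 | intermediate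
16 | [(2R)-2-[2-(3-methylbutanoyloxy)-4-(1,2,4-trioxolan-3-yl)phenyl]oxiran-2-yl]methyl 3-methylbutanoate (either configuration at the trioxolane carbon) | CC(C)CC(=O)OC[C@@]1(c2ccc(C3OCOO3)cc2OC(=O)CC(C)C)CO1 | intermediate
17 | [(2R)-2-[4-formyl-2-(3-methylbutanoyloxy)phenyl]oxiran-2-yl]methyl 3-methylbutanoate | CC(C)CC(=O)OC[C@@]1(c2ccc(C=O)cc2OC(=O)CC(C)C)CO1 | target

**Step count**

Total steps: 8. Longest linear sequence: 7 (steps 1–4 and 6–8, from 1); step 5 is a one-step side branch.

**Steps most likely to fail**

1. Step 6. The acyloxymethyl arm can chelate lanthanum together with the ketone oxygen, so the catalyst may not read it like a methyl group and facial selectivity may be poor. Addition to the hindered ortho-silyloxy ketone may also be slow, which would let enolisation, acyl migration or ylide attack at the ester compete. The fallback uses known chemistry, sets out from 8 and returns at 12.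
   - The ketone of 8 would be methylenated under non-basic Takai–Lombardo conditions (Zn, CH2Br2, TiCl4, THF, 0 °C to rt) to 2-[4-ethenyl-2-(triisopropylsilyloxy)phenyl]prop-2-en-1-yl 3-methylbutanoate F1.
   - The ester would be cleaved reductively (i-Bu2AlH, CH2Cl2, −78 °C) to 2-[4-ethenyl-2-(triisopropylsilyloxy)phenyl]prop-2-en-1-ol F2.
   - Sharpless asymmetric epoxidation (Ti(Oi-Pr)4, L-(+)-diethyl tartrate, t-BuOOH, 4 Å MS, CH2Cl2, −20 °C) acts only on the allylic alcohol and not on the styrene, and should give [(2S)-2-[4-ethenyl-2-(triisopropylsilyloxy)phenyl]oxiran-2-yl]methanol F3. F3 has the same arrangement in space as (R)-12; the descriptor differs only because C9 outranks the free hydroxymethyl carbon.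
   - Acylation with 13 (Et3N, DMAP cat., CH2Cl2, 0 °C) rejoins the route at 12.

2. Step 7. The free phenoxide may open the neighbouring benzylic oxirane (push from the ortho oxygen or cyclic ether formation), or the ester may scramble between the C10 oxygen and the phenoxide, before O-acylation takes place. The fallback sets out from 12 and returns at 15.
   - Desilylation with Bu4NF buffered by AcOH (THF, 0 °C) keeps the oxygen protonated and should give the neutral phenol [(2R)-2-(4-ethenyl-2-hydroxyphenyl)oxiran-2-yl]methyl 3-methylbutanoate F4.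
   - F4 would be used at once in a Steglich esterification with 5 (DCC, DMAP cat., CH2Cl2, 0 °C) to reach 15.

3. Step 8. The ozonide may be reduced incompletely, the aldehyde may be over-oxidised, or peroxidic by-products may open the oxirane during warming. The fallback sets out from 15 and returns at 17.
   - Upjohn dihydroxylation of the styrene (OsO4 cat., N-methylmorpholine N-oxide, acetone/H2O, rt) should give [(2R)-2-[4-(1,2-dihydroxyethyl)-2-(3-methylbutanoyloxy)phenyl]oxiran-2-yl]methyl 3-methylbutanoate F5 as a mixture of carbinol epimers.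
   - Glycol cleavage (NaIO4, THF/pH 7 buffer, 0 °C) would then give 17.

**Further compounds**

F1 | step 6 | 2-[4-ethenyl-2-(triisopropylsilyloxy)phenyl]prop-2-en-1-yl 3-methylbutanoate | C=C(COC(=O)CC(C)C)c1ccc(C=C)cc1O[Si](C(C)C)(C(C)C)C(C)C
F2 | step 6 | 2-[4-ethenyl-2-(triisopropylsilyloxy)phenyl]prop-2-en-1-ol | C=C(CO)c1ccc(C=C)cc1O[Si](C(C)C)(C(C)C)C(C)C
F3 | step 6 | [(2S)-2-[4-ethenyl-2-(triisopropylsilyloxy)phenyl]oxiran-2-yl]methanol | OC[C@@]1(c2ccc(C=C)cc2O[Si](C(C)C)(C(C)C)C(C)C)CO1
F4 | step 7 | [(2R)-2-(4-ethenyl-2-hydroxyphenyl)oxiran-2-yl]methyl 3-methylbutanoate | CC(C)CC(=O)OC[C@@]1(c2ccc(C=C)cc2O)CO1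
F5 | step 8 | [(2R)-2-[4-(1,2-dihydroxyethyl)-2-(3-methylbutanoyloxy)phenyl]oxiran-2-yl]methyl 3-methylbutanoate | CC(C)CC(=O)OC[C@@]1(c2ccc(C(O)CO)cc2OC(=O)CC(C)C)CO1
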